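The route disconnects the O1–C8a bond of ring C, which lies ortho to the C8 methoxy group of the electron-rich ring A. One anodic dehydrogenative C–H/O–H cyclisation closes the pyranone by joining the enol oxygen of a 1,3-diketone to the free ortho carbon of its 2,4,5-trimethoxyphenyl ring, so the existing ortho methoxy group becomes the C5 oxygen. The precursor is 1-[4-(benzyloxy)-2,3-dimethoxyphenyl]-3-(2,4,5-trimethoxyphenyl)propane-1,3-dione. Its benzyl ether withstands the base used to assemble it and leaves together with the chelated 5-methyl group in a single boron trichloride step.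

Key step: step 4

Remark: the target has no stereocentre and no configurationally stable axis, so it is achiral and the route needs no stereocontrol.

Design note: the B-ring phenol is carried as a benzyl ether because it is inert to amide base and to the anode and is cleaved by the same Lewis acid that frees the 5-OH. Ring A needs no extra electronic bias, since its para-dimethoxy pattern should make it the more easily oxidised ring. The diketone is assembled from the B-ring methyl ketone and the A-ring acid, which makes a separate oxidation of the B-ring carbon unnecessary.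

Step 1
Reactants: 1 1-(2,3,4-trihydroxyphenyl)ethanone (gallacetophenone)
Product: 2 1-[4-(benzyloxy)-2,3-dihydroxyphenyl]ethanone
Conditions: BnBr (1.05 equiv), NaHCO3 (1.5 equiv), DMF, 40 °C
Reagents that add atoms: benzyl bromide, BrCc1ccccc1
Why: Williamson etherification under weak-base control: the 4-OH is para to the acetyl group and the most acidic, whereas the 2-OH is held in a hydrogen bond to the carbonyl and the 3-OH is only meta to it, so hydrogen carbonate should ionise and benzylate O4 alone.

Step 2
Reactants: 2 1-[4-(benzyloxy)-2,3-dihydroxyphenyl]ethanone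
Product: 3 1-[4-(benzyloxy)-2,3-dimethoxyphenyl]ethanone
Conditions: MeI (4 equiv), K2CO3 (4 equiv), DMF, 50 °C
Reagents that add atoms: iodomethane, CI
Why: Williamson O-methylation of both remaining phenols; carbonate in warm DMF is strong enough to break the 2-OH chelate but too weak to enolise the aryl methyl ketone, so C-methylation is not expected and the benzyl ether is untouched.

Step 3
Reactants: 3 1-[4-(benzyloxy)-2,3-dimethoxyphenyl]ethanone; 4 2,4,5-trimethoxybenzoic acid
Product: 8 1-[4-(benzyloxy)-2,3-dimethoxyphenyl]-3-(2,4,5-trimethoxyphenyl)propane-1,3-dione, via 2,4,5-trimethoxybenzoyl chloride 5 (not isolated), via lithium enolate 6 (not isolated), via lithium diketonate 7 (not isolated)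
Conditions: (a) 4, SOCl2, toluene, 70 °C, then evaporation; (b) 3, LiHMDS (2.5 equiv), THF, −78 °C; then 5 in THF, −78 → 0 °C; 1 M HCl quench
Reagents that add atoms: thionyl chloride, O=S(Cl)Cl (supplies only the chlorine of 5); lithium bis(trimethylsilyl)amide, [Li]N([Si](C)(C)C)[Si](C)(C)C (supplies only the lithium of 6 and 7); the isolated product 8 holds atoms of 3 and 4 alone
Why: Crossed Claisen-type C-acylation of a preformed lithium enolate by an aroyl chloride: the second equivalent of amide turns the product into its chelated lithium diketonate 7 as it forms, which blocks proton transfer to 6 and a second acylation, while the benzyl and methyl ethers are inert to LiHMDS at low temperature.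

Step 4
Reactants: 8 1-[4-(benzyloxy)-2,3-dimethoxyphenyl]-3-(2,4,5-trimethoxyphenyl)propane-1,3-dione
Product: 9 2-[4-(benzyloxy)-2,3-dimethoxyphenyl]-5,7,8-trimethoxy-4H-chromen-4-one (4'-benzyloxy-5,7,8,2',3'-pentamethoxyflavone)
Conditions: graphite anode, Pt cathode, undivided cell, n-Bu4NPF6 (0.1 M), HFIP/CH2Cl2 4:1 (0.02 M in 8), constant current 3 mA cm⁻², about 2.2 F mol⁻¹, rt
Reagents that add atoms: none
Why: Proposed new method: the anode takes one electron from ring A of the enolised diketone 8 (the only ring with a para-dimethoxy pair) to give an arene radical cation, the enol oxygen on the carbon bearing ring B adds to C6 of the 2,4,5-trimethoxyphenyl group (the C–H carbon ortho to both the acyl-bearing carbon and the 5-methoxy carbon), and loss of a proton, a second electron and a second proton rearomatises the ring to the chromone while the cathode reduces the protons to H2. The closest known reaction types are the anodic dehydrogenative lactonisation of biaryl-2-carboxylic acids and the oxidative C–H/O–H cyclisation of α-aryl ketone enols to benzofurans, both of which trap an electron-rich arene radical cation with a tethered oxygen nucleophile; an enol closing a pyranone in this way is not established. Ring C closes in a 6-endo-trig sense, since the attacked arene bond (the future C4a–C8a) ends up inside the new ring, and no stereocentre is created. Ring A has to be oxidised before ring B, which its hydroquinone-diether pattern should secure, because ring B is a 1,2,3-trioxygenated arene whose central methoxy group is twisted and whose 4-oxygen is tied up in conjugation with the carbonyl, and the benzyl ether offers nothing oxidisable at that potential. Attack at C–H has to beat ipso attack at the methoxy-bearing ortho carbon: only the C–H adduct can lose a proton and rearomatise, whereas the ipso adduct has no such exit in non-nucleophilic HFIP and should revert. Further oxidation of 9 is held back by stopping near 2 F mol⁻¹ and by the lower electron density of its ring A, where the 8-methoxy group is flanked on both sides and the pyranone withdraws charge.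

Step 5
Reactants: 9 2-[4-(benzyloxy)-2,3-dimethoxyphenyl]-5,7,8-trimethoxy-4H-chromen-4-one
Product: 11 5-hydroxy-2-(4-hydroxy-2,3-dimethoxyphenyl)-7,8-dimethoxy-4H-chromen-4-one (5,4'-dihydroxy-7,8,2',3'-tetramethoxyflavone), via bis(dichloroboryloxy)flavone 10 (not isolated)
Conditions: BCl3 (4 equiv), C6HMe5 (3 equiv), CH2Cl2, −78 → 0 °C; then H2O, rt
Reagents that add atoms: boron trichloride, ClB(Cl)Cl (supplies only the boron and chlorine of 10; the target holds atoms of 9 alone)
Why: Lewis-acid ether cleavage: BCl3 removes the benzyl group at low temperature as a benzyl cation that pentamethylbenzene captures by Friedel–Crafts alkylation, and on warming it cleaves only the 5-methyl ether, whose oxygen sits peri to the C4 carbonyl and forms a six-membered boron chelate, before water hydrolyses 10 to the two phenols.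

Compound list
1 | 1-(2,3,4-trihydroxyphenyl)ethanone (gallacetophenone) | CC(=O)c1ccc(O)c(O)c1O | starting material
2 | 1-[4-(benzyloxy)-2,3-dihydroxyphenyl]ethanone | CC(=O)c1ccc(OCc2ccccc2)c(O)c1O | intermediate
3 | 1-[4-(benzyloxy)-2,3-dimethoxyphenyl]ethanone | CC(=O)c1ccc(OCc2ccccc2)c(OC)c1OC | intermediate
4 | 2,4,5-trimethoxybenzoic acid | COc1cc(OC)c(C(=O)O)cc1OC | starting material
5 | 2,4,5-trimethoxybenzoyl chloride | COc1cc(OC)c(C(=O)Cl)cc1OC | intermediate (not isolated)
6 | lithium enolate of 3, lithium 1-[4-(benzyloxy)-2,3-dimethoxyphenyl]ethen-1-olate | [Li]OC(=C)c1ccc(OCc2ccccc2)c(OC)c1OC | intermediate (not isolated)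
7 | lithium diketonate of 8 (Z-configured chelated enolate) | COc1cc(OC)c(C(=O)/C=C(\O[Li])c2ccc(OCc3ccccc3)c(OC)c2OC)cc1OC | intermediate (not isolated)
8 | 1-[4-(benzyloxy)-2,3-dimethoxyphenyl]-3-(2,4,5-trimethoxyphenyl)propane-1,3-dione | COc1cc(OC)c(C(=O)CC(=O)c2ccc(OCc3ccccc3)c(OC)c2OC)cc1OC | intermediate
9 | 2-[4-(benzyloxy)-2,3-dimethoxyphenyl]-5,7,8-trimethoxy-4H-chromen-4-one | COc1cc(OC)c2c(=O)cc(-c3ccc(OCc4ccccc4)c(OC)c3OC)oc2c1OC | intermediate
10 | 5-(dichloroboryloxy)-2-[4-(dichloroboryloxy)-2,3-dimethoxyphenyl]-7,8-dimethoxy-4H-chromen-4-one | COc1cc(OB(Cl)Cl)c2c(=O)cc(-c3ccc(OB(Cl)Cl)c(OC)c3OC)oc2c1OC | intermediate (not isolated)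
11 | 5-hydroxy-2-(4-hydroxy-2,3-dimethoxyphenyl)-7,8-dimethoxy-4H-chromen-4-one | COc1cc(O)c2c(=O)cc(-c3ccc(O)c(OC)c3OC)oc2c1OC | target

Total step count: 5. Longest linear sequence: 5 steps (1 → 2 → 3 → 8 → 9 → 11); acid 4 is bought and activated in the flask within step 3.

Steps most likely to fail

Step 4. The closure may run through the methoxy-bearing ortho carbon instead of the C–H carbon, the diketone may couple oxidatively at its central carbon, or the product may be oxidised further. The fallback uses known chemistry, sets out from ketone 3 and returns at flavone 9; it places the O1 oxygen in the A-ring building block instead of forming the O1–C8a bond late. A haloform reaction (NaOCl, NaOH, aqueous dioxane, 60 °C) should cut 3 down to 4-(benzyloxy)-2,3-dimethoxybenzoic acid F1. Commercial 1,2,3,5-tetramethoxybenzene F2 is acetylated with AcCl/AlCl3 in ether, the aluminium chelate removing the flanked ortho methyl group in the same pot, which should give 1-(2-hydroxy-3,4,6-trimethoxyphenyl)ethanone F3. Steglich esterification (EDC·HCl, DMAP, CH2Cl2) joins F1 and F3 to 2-acetyl-3,5,6-trimethoxyphenyl 4-(benzyloxy)-2,3-dimethoxybenzoate F4. Baker–Venkataraman rearrangement (KOH, pyridine, 50 °C) moves the aroyl group to carbon and should give 1-[4-(benzyloxy)-2,3-dimethoxyphenyl]-3-(2-hydroxy-3,4,6-trimethoxyphenyl)propane-1,3-dione F5. Acid-catalysed cyclodehydration (TsOH, toluene, 80 °C) then closes the pyranone to 9.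

Step 5. During the warm-up needed for the 5-methyl group, a second methyl ether may be lost, most likely the 3'-methoxy group next to the newly formed 4'-O–B bond; alternatively the 5-O-demethylation may stay incomplete at a temperature that spares the others. The fallback sets out from 9 and returns at 11, and it separates the two deprotections into orthogonal operations. Magnesium iodide etherate (toluene/Et2O, 60 °C) acts only through the carbonyl chelate and should cleave the 5-methyl ether alone, giving 2-[4-(benzyloxy)-2,3-dimethoxyphenyl]-5-hydroxy-7,8-dimethoxy-4H-chromen-4-one F6. Neutral hydrogenolysis (H2, Pd/C, EtOAc/THF, rt) then removes the benzyl group and gives 11.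

Step 1. Alkylation may spread to O3 or go on to a dibenzyl ether once O4 has reacted. The fallback sets out from 1 and returns at 2, and it masks the vicinal diol during the alkylation. In aqueous borax/NaOH the 2,3-diol of 1 is tied up as the cyclic borate, sodium 4-acetyl-2,2,7-trihydroxy-1,3,2-benzodioxaborol-2-uide F7, so that only O4 is left as a free phenoxide. Benzyl bromide with a phase-transfer catalyst should alkylate it to sodium 4-acetyl-7-(benzyloxy)-2,2-dihydroxy-1,3,2-benzodioxaborol-2-uide F8. Acidification with dilute HCl hydrolyses the borate and gives 2.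

Further compounds
F1 | step 4 | 4-(benzyloxy)-2,3-dimethoxybenzoic acid | O=C(O)c1ccc(OCc2ccccc2)c(OC)c1OC
F2 | step 4 | 1,2,3,5-tetramethoxybenzene | COc1cc(OC)c(OC)c(OC)c1
F3 | step 4 | 1-(2-hydroxy-3,4,6-trimethoxyphenyl)ethanone | CC(=O)c1c(OC)cc(OC)c(OC)c1O
F4 | step 4 | 2-acetyl-3,5,6-trimethoxyphenyl 4-(benzyloxy)-2,3-dimethoxybenzoate | CC(=O)c1c(OC)cc(OC)c(OC)c1OC(=O)c1ccc(OCc2ccccc2)c(OC)c1OC
F5 | step 4 | 1-[4-(benzyloxy)-2,3-dimethoxyphenyl]-3-(2-hydroxy-3,4,6-trimethoxyphenyl)propane-1,3-dione | COc1cc(OC)c(C(=O)CC(=O)c2ccc(OCc3ccccc3)c(OC)c2OC)c(O)c1OC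
F6 | step 5 | 2-[4-(benzyloxy)-2,3-dimethoxyphenyl]-5-hydroxy-7,8-dimethoxy-4H-chromen-4-one | COc1cc(O)c2c(=O)cc(-c3ccc(OCc4ccccc4)c(OC)c3OC)oc2c1OC
F7 | step 1 | sodium 4-acetyl-2,2,7-trihydroxy-1,3,2-benzodioxaborol-2-uide | CC(=O)c1ccc(O)c2O[B-](O)(O)Oc12.[Na+]
F8 | step 1 | sodium 4-acetyl-7-(benzyloxy)-2,2-dihydroxy-1,3,2-benzodioxaborol-2-uide | CC(=O)c1ccc(OCc3ccccc3)c2O[B-](O)(O)Oc12.[Na+]
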